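Everything rests on opening ring C at its aryl ether bond O1–C8a together with the bond from the neighbouring ring-A carbon C8 to the side chain. In one operation a 7-silyloxy aryne spanning C8 and C8a takes up the tethered C2 alkoxide at C8a, which closes the pyran ring, and the C8 aryllithium left behind is acylated by the complete side chain as its Weinreb amide. The precursor is an open-chain fluoroarene whose C4 ketone is masked as a 1,3-dithiane and whose (S)-carbinol comes from an epoxide. The feature exploited is the contiguous array C7–O, C8–side chain, C8a–O1 on ring A.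

Key step: step 16

Remark: ring atoms are numbered as in a flavanone (ring C: O1, C2, C3, C4; ring A: C4a, C5–C8, C8a). The nine side-chain carbons are called chain C1–C9, starting at the carbon on C8. TBS = tert-butyldimethylsilyl, TIPS = triisopropylsilyl, TMS = trimethylsilyl.
Assumption: compounds 1, 6, 12 and 16 are taken as purchased. The facial sense of the catalyst in step 11 is assigned by analogy and would be checked on the first run.

Step 1
Reactants: 1 3-fluoro-5-methoxyphenol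
Product: 2 (3-fluoro-5-methoxyphenoxy)triisopropylsilane
Conditions: TIPSCl, imidazole, DMF, rt
Reagents that add atoms: chlorotriisopropylsilane, CC(C)[Si](Cl)(C(C)C)C(C)C
Why: Silyl ether formation at the phenol; the bulky TIPS group later shields both of its ortho positions in step 2 and resists 1,3-silyl migration to an ortho carbanion in step 16.

Step 2
Reactants: 2 (3-fluoro-5-methoxyphenoxy)triisopropylsilane
Product: 4 2-fluoro-6-methoxy-4-(TIPSO)benzaldehyde, via aryllithium 3 (not isolated)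
Conditions: n-BuLi, THF, –78 °C; DMF, –78 °C; aq. NH4Cl
Reagents that add atoms: N,N-dimethylformamide, CN(C)C=O
Why: Directed ortho-metalation at the only ring position flanked by F and OMe and not shielded by OTIPS, followed by formylation; at –78 °C the ortho-fluoro aryllithium should not yet lose LiF.

Step 3
Reactants: 4 2-fluoro-6-methoxy-4-(TIPSO)benzaldehyde
Product: 5 2-[2-fluoro-6-methoxy-4-(TIPSO)phenyl]-1,3-dithiane
Conditions: HS(CH2)3SH, BF3·OEt2 (cat.), CH2Cl2, 0 °C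
Reagents that add atoms: propane-1,3-dithiol, SCCCS
Why: Lewis-acid-catalysed dithioacetalisation; the dithiane serves as the acyl-anion equivalent (Corey–Seebach umpolung) in step 7 and as the mask of the C4 ketone through steps 16 and 17.

Step 4
Reactants: 6 2-chloro-1-(4-hydroxyphenyl)ethan-1-one
Product: 7 2-chloro-1-[4-(TBSO)phenyl]ethan-1-one
Conditions: TBSOTf, 2,6-lutidine, CH2Cl2, –78 to 0 °C
Reagents that add atoms: tert-butyldimethylsilyl trifluoromethanesulfonate, CC(C)(C)[Si](C)(C)OS(=O)(=O)C(F)(F)F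
Why: Phenol silylation with a hindered, non-nucleophilic base, which should avoid N-alkylation of the base by the phenacyl chloride.

Step 5
Reactants: 7 2-chloro-1-[4-(TBSO)phenyl]ethan-1-one
Product: 8 (R)-2-chloro-1-[4-(TBSO)phenyl]ethan-1-ol
Conditions: RuCl[(S,S)-TsDPEN](p-cymene) (1 mol%), HCO2H/Et3N (5:2), EtOAc, rt
Reagents that add atoms: none
Why: Noyori-type asymmetric transfer hydrogenation through the six-membered Ru–H/N–H transition state, in which the CH–π contact between p-cymene and the aryl group fixes the face of hydride delivery; the (S,S) catalyst should give the R chlorohydrin (the descriptor differs from that of the parent 1-arylethanol only because CH2Cl outranks aryl).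

Step 6
Reactants: 8 (R)-2-chloro-1-[4-(TBSO)phenyl]ethan-1-ol
Product: 9 (R)-2-[4-(TBSO)phenyl]oxirane
Conditions: NaH, THF, 0 °C to rt
Reagents that add atoms: none
Why: Intramolecular Williamson etherification (SN2 at CH2Cl); the stereocentre is not touched, and the absence of hydroxide or methoxide spares the aryl silyl ether.

Step 7
Reactants: 5 2-[2-fluoro-6-methoxy-4-(TIPSO)phenyl]-1,3-dithiane; 9 (R)-2-[4-(TBSO)phenyl]oxirane
Product: 11 (S)-2-{2-[2-fluoro-6-methoxy-4-(TIPSO)phenyl]-1,3-dithian-2-yl}-1-[4-(TBSO)phenyl]ethan-1-ol, via lithiated dithiane 10 (not isolated)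
Conditions: n-BuLi, THF, –78 to –30 °C; then 9, –30 to 0 °C; aq. NH4Cl
Reagents that add atoms: none
Why: Corey–Seebach alkylation: the 2-lithio-1,3-dithiane opens the epoxide by SN2 at its unsubstituted carbon, so the carbinol centre keeps its arrangement (R becomes S only through the change in CIP ranking).

Step 8
Reactants: 12 4-(4-hydroxyphenyl)butan-2-one
Product: 13 4-[4-(TBSO)phenyl]butan-2-one
Conditions: TBSCl, imidazole, DMF, rt
Reagents that add atoms: tert-butylchlorodimethylsilane, CC(C)(C)[Si](C)(C)Cl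
Why: Standard silyl ether formation at the phenol.

Step 9
Reactants: 13 4-[4-(TBSO)phenyl]butan-2-one
Product: 15 trimethyl({4-[4-(TBSO)phenyl]but-1-en-2-yl}oxy)silane, via lithium enolate 14 (not isolated)
Conditions: LDA, THF, –78 °C; TMSCl, –78 °C to rt
Reagents that add atoms: chlorotrimethylsilane, C[Si](C)(C)Cl
Why: Kinetic deprotonation of the methyl ketone at the less substituted side and O-silylation should give the terminal silyl enol ether.

Step 10
Reactants: 16 4-(TBSO)benzaldehyde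
Product: 17 (E)-3-[4-(TBSO)phenyl]prop-2-enal
Conditions: Ph3P=CHCHO (1.05 equiv), toluene, 80 °C
Reagents that add atoms: (triphenylphosphoranylidene)acetaldehyde, O=CC=P(c1ccccc1)(c1ccccc1)c1ccccc1
Why: Wittig olefination with a stabilised ylide, which should give the E enal; the ylide is kept near one equivalent to limit a second homologation.

Step 11
Reactants: 15 trimethyl({4-[4-(TBSO)phenyl]but-1-en-2-yl}oxy)silane; 17 (E)-3-[4-(TBSO)phenyl]prop-2-enal
Product: 19 (5R,6E)-5-hydroxy-1,7-bis[4-(TBSO)phenyl]hept-6-en-3-one, via trichlorosilyl aldolate 18 (not isolated)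
Conditions: SiCl4, (R,R)-bisphosphoramide [two (R)-N,N'-dimethyl-1,1'-binaphthyl-2,2'-diamine phosphoramide units joined through N,N'-dimethylpentane-1,5-diamine] (5 mol%), i-Pr2NEt (10 mol%), CH2Cl2, –78 °C; aq. NaHCO3
Reagents that add atoms: none
Why: Lewis-base-catalysed Mukaiyama aldol addition, in which the chiral phosphoramide-bound trichlorosilyl cation activates the enal and shields one face; the (R,R) catalyst is expected to direct the enol ether to the Re face (5R), and the (S,S) antipode would be taken if the first run shows the opposite sense.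

Step 12
Reactants: 19 (5R,6E)-5-hydroxy-1,7-bis[4-(TBSO)phenyl]hept-6-en-3-one
Product: 20 (1E,3R,5S)-5-hydroxy-1,7-bis[4-(TBSO)phenyl]hept-1-en-3-yl acetate
Conditions: SmI2 (20 mol%), CH3CHO (6 equiv), THF, –10 °C
Reagents that add atoms: acetaldehyde, CC=O
Why: Evans–Tishchenko reduction: the samarium-bound hemiacetal formed from the allylic hydroxyl and acetaldehyde delivers hydride intramolecularly to the ketone through a chair-like bicyclic transition state, which should set the new carbinol 1,3-anti (S) and leave the acetate on the allylic oxygen.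

Step 13
Reactants: 20 (1E,3R,5S)-5-hydroxy-1,7-bis[4-(TBSO)phenyl]hept-1-en-3-yl acetate
Product: 21 (1E,3R,5S)-5-(TBSO)-1,7-bis[4-(TBSO)phenyl]hept-1-en-3-yl acetate
Conditions: TBSCl, imidazole, DMF, rt
Reagents that add atoms: tert-butylchlorodimethylsilane, CC(C)(C)[Si](C)(C)Cl
Why: Silylation of the free secondary alcohol under mild, non-Lewis-acidic conditions that should not ionise the electron-rich cinnamyl acetate.

Step 14
Reactants: 21 (1E,3R,5S)-5-(TBSO)-1,7-bis[4-(TBSO)phenyl]hept-1-en-3-yl acetate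
Product: 24 (3R,4E,7S)-7-(TBSO)-3,9-bis[4-(TBSO)phenyl]non-4-enoic acid, via ketene silyl acetal 22 (not isolated), via trimethylsilyl ester 23 (not isolated)
Conditions: LDA, TMSCl (in situ), THF, –78 °C to rt, then 50 °C; aq. citric acid
Reagents that add atoms: none
Why: Ireland–Claisen rearrangement: the ketene silyl acetal of the allylic acetate rearranges through a chair transition state with the silyloxyalkyl chain equatorial, which should give the E alkene and transfer the R configuration of the allylic carbinol suprafacially to the new aryl-bearing carbon (3R).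

Step 15
Reactants: 24 (3R,4E,7S)-7-(TBSO)-3,9-bis[4-(TBSO)phenyl]non-4-enoic acid
Product: 25 (3R,4E,7S)-N-methoxy-N-methyl-7-(TBSO)-3,9-bis[4-(TBSO)phenyl]non-4-enamide
Conditions: MeNHOMe·HCl, EDC·HCl, HOBt, i-Pr2NEt, CH2Cl2, 0 °C to rt
Reagents that add atoms: N,O-dimethylhydroxylamine hydrochloride, CNOC.Cl
Why: Carbodiimide-mediated amide coupling; the stereocentre is beta to the carboxyl group and is not at risk.

Step 16
Reactants: 11 (S)-2-{2-[2-fluoro-6-methoxy-4-(TIPSO)phenyl]-1,3-dithian-2-yl}-1-[4-(TBSO)phenyl]ethan-1-ol; 25 (3R,4E,7S)-N-methoxy-N-methyl-7-(TBSO)-3,9-bis[4-(TBSO)phenyl]non-4-enamide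
Product: 29 (3R,4E,7S)-7-(TBSO)-3,9-bis[4-(TBSO)phenyl]-1-{(2S)-5-methoxy-2-[4-(TBSO)phenyl]-7-(TIPSO)spiro[chromane-4,2'-[1,3]dithian]-8-yl}non-4-en-1-one, via dilithio species 26 (not isolated), via aryne 27 (not isolated), via aryllithium 28 (not isolated)
Conditions: s-BuLi (2.1 equiv), PMDTA, THF, –78 °C; –78 to –30 °C; then 25, –78 to 0 °C; aq. NH4Cl
Reagents that add atoms: none
Why: Two equivalents of s-BuLi first give the lithium alkoxide and then, under acidity control by PMDTA, metalate C8 next to fluorine; on warming LiF is lost to give aryne 27 spanning C8 and C8a. The tethered alkoxide adds to C8a in a 6-exo-dig closure that forms the O1–C8a bond and ring C, and the C8 aryllithium 28 so formed is acylated by Weinreb amide 25 through its stable chelated tetrahedral adduct (Weinreb ketone synthesis). The closest known reaction types are the anionic benzyne cyclisation of tethered alkoxides and the nucleophile addition–electrophile trapping of arynes generated from ortho-lithiated fluoroarenes. No new stereocentre is formed, and C2 keeps its S configuration because its C–O bond is not broken. The needed regioselectivity (oxygen at C8a, carbon at C8) is secured twice: by the tether (six- against seven-membered ring) and by the inductively withdrawing C7 silyloxy group, which directs nucleophiles to the distal aryne carbon and stabilises the carbanion at C8. The dithiane keeps C4 non-electrophilic and non-enolisable, so the aryllithium should not be quenched and ring C cannot reopen.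

Step 17
Reactants: 29 (3R,4E,7S)-7-(TBSO)-3,9-bis[4-(TBSO)phenyl]-1-{(2S)-5-methoxy-2-[4-(TBSO)phenyl]-7-(TIPSO)spiro[chromane-4,2'-[1,3]dithian]-8-yl}non-4-en-1-one
Product: 30 (1S,3R,4E,7S)-7-(TBSO)-3,9-bis[4-(TBSO)phenyl]-1-{(2S)-5-methoxy-2-[4-(TBSO)phenyl]-7-(TIPSO)spiro[chromane-4,2'-[1,3]dithian]-8-yl}non-4-en-1-ol
Conditions: (R)-2-methyl-CBS-oxazaborolidine (0.5 equiv), catecholborane, toluene, –40 to –20 °C
Reagents that add atoms: none
Why: Corey–Bakshi–Shibata reduction: the ketone binds to the oxazaborolidine boron anti to the large, doubly ortho-substituted aryl group, so hydride is delivered to one face and the R catalyst should give the S carbinol; catecholborane leaves the alkene untouched and the dithiane ensures that no second ketone is present.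

Step 18
Reactants: 30 (1S,3R,4E,7S)-7-(TBSO)-3,9-bis[4-(TBSO)phenyl]-1-{(2S)-5-methoxy-2-[4-(TBSO)phenyl]-7-(TIPSO)spiro[chromane-4,2'-[1,3]dithian]-8-yl}non-4-en-1-ol
Product: 31 (2S)-8-{(1S,3R,4E,7S)-1-hydroxy-7-(TBSO)-3,9-bis[4-(TBSO)phenyl]non-4-en-1-yl}-5-methoxy-2-[4-(TBSO)phenyl]-7-(TIPSO)chroman-4-one
Conditions: MeI, CaCO3, MeCN/H2O (9:1), 45 °C
Reagents that add atoms: water, O
Why: Alkylative hydrolysis of the dithioketal (S-methylation, ring opening to an aryl-stabilised thionium ion, addition of water) under buffered, non-oxidising conditions that should spare the alkene, the silyl ethers and the acid-labile benzylic carbinol.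

Step 19
Reactants: 31 (2S)-8-{(1S,3R,4E,7S)-1-hydroxy-7-(TBSO)-3,9-bis[4-(TBSO)phenyl]non-4-en-1-yl}-5-methoxy-2-[4-(TBSO)phenyl]-7-(TIPSO)chroman-4-one
Product: 32 (2S)-8-[(1S,3R,4E,7S)-1,7-dihydroxy-3,9-bis(4-hydroxyphenyl)non-4-en-1-yl]-7-hydroxy-2-(4-hydroxyphenyl)-5-methoxychroman-4-one
Conditions: Bu4NF, AcOH (1:1), THF, 0 °C to rt
Reagents that add atoms: none
Why: Fluoride-induced cleavage of the four aryl silyl ethers and the secondary silyl ether; buffering with acetic acid should prevent base-induced opening of ring C (retro-oxa-Michael) and so racemisation at C2.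

Compound list
1 | 3-fluoro-5-methoxyphenol | COc1cc(O)cc(F)c1 | starting material
2 | (3-fluoro-5-methoxyphenoxy)triisopropylsilane | COc1cc(F)cc(O[Si](C(C)C)(C(C)C)C(C)C)c1 | intermediate
3 | 2-fluoro-6-methoxy-4-(TIPSO)phenyllithium | COc1cc(O[Si](C(C)C)(C(C)C)C(C)C)cc(F)c1[Li] | intermediate
4 | 2-fluoro-6-methoxy-4-(TIPSO)benzaldehyde | COc1cc(O[Si](C(C)C)(C(C)C)C(C)C)cc(F)c1C=O | intermediate
5 | 2-[2-fluoro-6-methoxy-4-(TIPSO)phenyl]-1,3-dithiane | COc1cc(O[Si](C(C)C)(C(C)C)C(C)C)cc(F)c1C1SCCCS1 | intermediate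
6 | 2-chloro-1-(4-hydroxyphenyl)ethan-1-one | O=C(CCl)c1ccc(O)cc1 | starting material
7 | 2-chloro-1-[4-(TBSO)phenyl]ethan-1-one | O=C(CCl)c1ccc(O[Si](C)(C)C(C)(C)C)cc1 | intermediate
8 | (R)-2-chloro-1-[4-(TBSO)phenyl]ethan-1-ol | O[C@@H](CCl)c1ccc(O[Si](C)(C)C(C)(C)C)cc1 | intermediate
9 | (R)-2-[4-(TBSO)phenyl]oxirane | CC(C)(C)[Si](C)(C)Oc1ccc([C@@H]2CO2)cc1 | intermediate
10 | 2-lithio derivative of dithiane 5 | COc1cc(O[Si](C(C)C)(C(C)C)C(C)C)cc(F)c1C1([Li])SCCCS1 | intermediate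
11 | (S)-2-{2-[2-fluoro-6-methoxy-4-(TIPSO)phenyl]-1,3-dithian-2-yl}-1-[4-(TBSO)phenyl]ethan-1-ol | COc1cc(O[Si](C(C)C)(C(C)C)C(C)C)cc(F)c1C1(C[C@H](O)c2ccc(O[Si](C)(C)C(C)(C)C)cc2)SCCCS1 | intermediate
12 | 4-(4-hydroxyphenyl)butan-2-one | CC(=O)CCc1ccc(O)cc1 | starting material
13 | 4-[4-(TBSO)phenyl]butan-2-one | CC(=O)CCc1ccc(O[Si](C)(C)C(C)(C)C)cc1 | intermediate
14 | lithium enolate of 13 (terminal) | [Li]OC(=C)CCc1ccc(O[Si](C)(C)C(C)(C)C)cc1 | intermediate
15 | trimethyl({4-[4-(TBSO)phenyl]but-1-en-2-yl}oxy)silane | C=C(O[Si](C)(C)C)CCc1ccc(O[Si](C)(C)C(C)(C)C)cc1 | intermediate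
16 | 4-(TBSO)benzaldehyde | O=Cc1ccc(O[Si](C)(C)C(C)(C)C)cc1 | starting material
17 | (E)-3-[4-(TBSO)phenyl]prop-2-enal | O=C/C=C/c1ccc(O[Si](C)(C)C(C)(C)C)cc1 | intermediate
18 | O-trichlorosilyl ether of aldol 19 | O=C(CCc1ccc(O[Si](C)(C)C(C)(C)C)cc1)C[C@@H](O[Si](Cl)(Cl)Cl)/C=C/c1ccc(O[Si](C)(C)C(C)(C)C)cc1 | intermediate
19 | (5R,6E)-5-hydroxy-1,7-bis[4-(TBSO)phenyl]hept-6-en-3-one | O=C(CCc1ccc(O[Si](C)(C)C(C)(C)C)cc1)C[C@@H](O)/C=C/c1ccc(O[Si](C)(C)C(C)(C)C)cc1 | intermediate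
20 | (1E,3R,5S)-5-hydroxy-1,7-bis[4-(TBSO)phenyl]hept-1-en-3-yl acetate | CC(=O)O[C@H](C[C@@H](O)CCc1ccc(O[Si](C)(C)C(C)(C)C)cc1)/C=C/c1ccc(O[Si](C)(C)C(C)(C)C)cc1 | intermediate
21 | (1E,3R,5S)-5-(TBSO)-1,7-bis[4-(TBSO)phenyl]hept-1-en-3-yl acetate | CC(=O)O[C@H](C[C@@H](O[Si](C)(C)C(C)(C)C)CCc1ccc(O[Si](C)(C)C(C)(C)C)cc1)/C=C/c1ccc(O[Si](C)(C)C(C)(C)C)cc1 | intermediate
22 | ketene trimethylsilyl acetal of acetate 21 | C=C(O[Si](C)(C)C)O[C@H](C[C@@H](O[Si](C)(C)C(C)(C)C)CCc1ccc(O[Si](C)(C)C(C)(C)C)cc1)/C=C/c1ccc(O[Si](C)(C)C(C)(C)C)cc1 | intermediate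
23 | trimethylsilyl ester of acid 24 | C[Si](C)(C)OC(=O)C[C@H](/C=C/C[C@@H](O[Si](C)(C)C(C)(C)C)CCc1ccc(O[Si](C)(C)C(C)(C)C)cc1)c1ccc(O[Si](C)(C)C(C)(C)C)cc1 | intermediate
24 | (3R,4E,7S)-7-(TBSO)-3,9-bis[4-(TBSO)phenyl]non-4-enoic acid | OC(=O)C[C@H](/C=C/C[C@@H](O[Si](C)(C)C(C)(C)C)CCc1ccc(O[Si](C)(C)C(C)(C)C)cc1)c1ccc(O[Si](C)(C)C(C)(C)C)cc1 | intermediate
25 | (3R,4E,7S)-N-methoxy-N-methyl-7-(TBSO)-3,9-bis[4-(TBSO)phenyl]non-4-enamide | CON(C)C(=O)C[C@H](/C=C/C[C@@H](O[Si](C)(C)C(C)(C)C)CCc1ccc(O[Si](C)(C)C(C)(C)C)cc1)c1ccc(O[Si](C)(C)C(C)(C)C)cc1 | intermediate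
26 | lithium alkoxide of 11 lithiated at C8 | COc1cc(O[Si](C(C)C)(C(C)C)C(C)C)c([Li])c(F)c1C1(C[C@H](O[Li])c2ccc(O[Si](C)(C)C(C)(C)C)cc2)SCCCS1 | intermediate
27 | C8/C8a aryne bearing the lithium alkoxide | COC1=C(C2(C[C@H](O[Li])c3ccc(O[Si](C)(C)C(C)(C)C)cc3)SCCCS2)C#CC(O[Si](C(C)C)(C(C)C)C(C)C)=C1 | intermediate
28 | (2S)-8-lithio-5-methoxy-2-[4-(TBSO)phenyl]-7-(TIPSO)spiro[chromane-4,2'-[1,3]dithiane] | COc1cc(O[Si](C(C)C)(C(C)C)C(C)C)c([Li])c2c1C1(C[C@@H](c3ccc(O[Si](C)(C)C(C)(C)C)cc3)O2)SCCCS1 | intermediate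
29 | (3R,4E,7S)-7-(TBSO)-3,9-bis[4-(TBSO)phenyl]-1-{(2S)-5-methoxy-2-[4-(TBSO)phenyl]-7-(TIPSO)spiro[chromane-4,2'-[1,3]dithian]-8-yl}non-4-en-1-one | COc1cc(O[Si](C(C)C)(C(C)C)C(C)C)c(C(=O)C[C@H](/C=C/C[C@@H](O[Si](C)(C)C(C)(C)C)CCc2ccc(O[Si](C)(C)C(C)(C)C)cc2)c2ccc(O[Si](C)(C)C(C)(C)C)cc2)c2c1C1(C[C@@H](c3ccc(O[Si](C)(C)C(C)(C)C)cc3)O2)SCCCS1 | intermediate
30 | (1S,3R,4E,7S)-7-(TBSO)-3,9-bis[4-(TBSO)phenyl]-1-{(2S)-5-methoxy-2-[4-(TBSO)phenyl]-7-(TIPSO)spiro[chromane-4,2'-[1,3]dithian]-8-yl}non-4-en-1-ol | COc1cc(O[Si](C(C)C)(C(C)C)C(C)C)c([C@@H](O)C[C@H](/C=C/C[C@@H](O[Si](C)(C)C(C)(C)C)CCc2ccc(O[Si](C)(C)C(C)(C)C)cc2)c2ccc(O[Si](C)(C)C(C)(C)C)cc2)c2c1C1(C[C@@H](c3ccc(O[Si](C)(C)C(C)(C)C)cc3)O2)SCCCS1 | intermediate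
31 | (2S)-8-{(1S,3R,4E,7S)-1-hydroxy-7-(TBSO)-3,9-bis[4-(TBSO)phenyl]non-4-en-1-yl}-5-methoxy-2-[4-(TBSO)phenyl]-7-(TIPSO)chroman-4-one | COc1cc(O[Si](C(C)C)(C(C)C)C(C)C)c([C@@H](O)C[C@H](/C=C/C[C@@H](O[Si](C)(C)C(C)(C)C)CCc2ccc(O[Si](C)(C)C(C)(C)C)cc2)c2ccc(O[Si](C)(C)C(C)(C)C)cc2)c2c1C(=O)C[C@@H](c1ccc(O[Si](C)(C)C(C)(C)C)cc1)O2 | intermediate
32 | (2S)-8-[(1S,3R,4E,7S)-1,7-dihydroxy-3,9-bis(4-hydroxyphenyl)non-4-en-1-yl]-7-hydroxy-2-(4-hydroxyphenyl)-5-methoxychroman-4-one | COc1cc(O)c([C@@H](O)C[C@H](/C=C/C[C@@H](O)CCc2ccc(O)cc2)c2ccc(O)cc2)c2c1C(=O)C[C@@H](c1ccc(O)cc1)O2 | target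

Total step count: 19. Longest linear sequence: 11 steps (steps 8, 9, 11, 12, 13, 14, 15, 16, 17, 18, 19, from 12 to 32).

Steps most likely to fail

Step 16. The hindered C8 aryllithium 28 may be protonated by the alpha-hydrogens of amide 25, or may add too slowly, so that ring C closes but the acylation does not follow. Fallback: setting out from 11, the same aryne cyclisation is run and quenched with iodine instead of 25, which should give (2S)-8-iodo-5-methoxy-2-[4-(TBSO)phenyl]-7-(TIPSO)spiro[chromane-4,2'-[1,3]dithiane] F1. Weinreb amide 25 is reduced with i-Bu2AlH (THF, –78 °C) to (3R,4E,7S)-7-(TBSO)-3,9-bis[4-(TBSO)phenyl]non-4-enal F2. Iodine–magnesium exchange on F1 (i-PrMgCl·LiCl, THF, 0 °C) and addition to F2 should give the carbinol, epimeric at chain C1, F3, and Parikh–Doering oxidation (SO3·pyridine, DMSO, i-Pr2NEt) returns to the route at ketone 29.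

Step 17. Low conversion or poor facial selectivity may result in the reduction of the doubly ortho-substituted aryl ketone next to the bulky OTIPS group. Fallback: setting out from 29, unselective reduction with LiBH4 (THF, 0 °C) should give 30 together with its chain-C1 (R) epimer F4, and the two are separated by chromatography. F4 is re-oxidised (Parikh–Doering) to 29 and recycled, and the route continues from 30.

Step 14. The lithium enolate of the allylic acetate may fragment (loss of ketene) or the electron-rich cinnamyl ester may ionise before the rearrangement. Fallback: setting out from 21, the acetate is cleaved reductively (i-Bu2AlH, CH2Cl2, –78 °C) to (1E,3R,5S)-5-(TBSO)-1,7-bis[4-(TBSO)phenyl]hept-1-en-3-ol F5. A neutral, thermal Eschenmoser–Claisen rearrangement (N,N-dimethylacetamide dimethyl acetal, xylene, 140 °C) should then give, with the same chair-controlled chirality transfer, (3R,4E,7S)-N,N-dimethyl-7-(TBSO)-3,9-bis[4-(TBSO)phenyl]non-4-enamide F6. F6 takes the place of 25 as the acylating agent in step 16, so the fallback returns to the route at 29.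

Further compounds
F1 | step 16 | (2S)-8-iodo-5-methoxy-2-[4-(TBSO)phenyl]-7-(TIPSO)spiro[chromane-4,2'-[1,3]dithiane] | COc1cc(O[Si](C(C)C)(C(C)C)C(C)C)c(I)c2c1C1(C[C@@H](c3ccc(O[Si](C)(C)C(C)(C)C)cc3)O2)SCCCS1
F2 | step 16 | (3R,4E,7S)-7-(TBSO)-3,9-bis[4-(TBSO)phenyl]non-4-enal | O=CC[C@H](/C=C/C[C@@H](O[Si](C)(C)C(C)(C)C)CCc1ccc(O[Si](C)(C)C(C)(C)C)cc1)c1ccc(O[Si](C)(C)C(C)(C)C)cc1
F3 | step 16 | carbinol 30 as the mixture of epimers at chain C1 | COc1cc(O[Si](C(C)C)(C(C)C)C(C)C)c(C(O)C[C@H](/C=C/C[C@@H](O[Si](C)(C)C(C)(C)C)CCc2ccc(O[Si](C)(C)C(C)(C)C)cc2)c2ccc(O[Si](C)(C)C(C)(C)C)cc2)c2c1C1(C[C@@H](c3ccc(O[Si](C)(C)C(C)(C)C)cc3)O2)SCCCS1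
F4 | step 17 | (1R) epimer of carbinol 30 | COc1cc(O[Si](C(C)C)(C(C)C)C(C)C)c([C@H](O)C[C@H](/C=C/C[C@@H](O[Si](C)(C)C(C)(C)C)CCc2ccc(O[Si](C)(C)C(C)(C)C)cc2)c2ccc(O[Si](C)(C)C(C)(C)C)cc2)c2c1C1(C[C@@H](c3ccc(O[Si](C)(C)C(C)(C)C)cc3)O2)SCCCS1
F5 | step 14 | (1E,3R,5S)-5-(TBSO)-1,7-bis[4-(TBSO)phenyl]hept-1-en-3-ol | O[C@H](C[C@@H](O[Si](C)(C)C(C)(C)C)CCc1ccc(O[Si](C)(C)C(C)(C)C)cc1)/C=C/c1ccc(O[Si](C)(C)C(C)(C)C)cc1
F6 | step 14 | (3R,4E,7S)-N,N-dimethyl-7-(TBSO)-3,9-bis[4-(TBSO)phenyl]non-4-enamide | CN(C)C(=O)C[C@H](/C=C/C[C@@H](O[Si](C)(C)C(C)(C)C)CCc1ccc(O[Si](C)(C)C(C)(C)C)cc1)c1ccc(O[Si](C)(C)C(C)(C)C)cc1
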